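**Retrosynthetic overview**
1. δ-Tocopherol ⇐ O-demethylation of its 6-methyl ether ⇐ key cut C4'–C5': a secondary (R)-tosylate on the C16 chroman half plus the primary Grignard reagent of the C11 (R)-4,8-dimethylnonyl half. A copper-catalysed SN2 coupling with inversion sets 4'R, completes the C27 skeleton and leaves nothing to remove.
2. Enabling feature: C4' is a methine that carries only CH3 and two unbranched CH2 neighbours (C3', C5'). The nearest branched atoms (quaternary C2 of the dihydropyran ring, and C8') are four bonds away and the only other functions are aryl ethers, so a 1-methylalkyl sulfonate at C4' is open to clean backside attack.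
3. C16 half: the C4' carbinol comes from Corey–Bakshi–Shibata reduction of an E-enone. The enone comes from an enantioselective domino Wacker–Heck reaction of a 2-(3-methylbut-3-enyl)phenol with methyl vinyl ketone, which makes the dihydropyran ring, C2 and the C1'–C2' bond in one step. The phenol comes from 4-methoxy-2-methylphenol by bromination and Negishi coupling.
4. C11 half: (R)-citronellyl bromide (C8' bought), one-carbon homologation with formaldehyde (this carbon becomes C5'), hydrogenation, bromination.
5. Rings: the benzene ring is bought; the dihydropyran ring is the only ring formed (step 3), before the key coupling.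

Key step: step 10

Remark: tocopherol locants are used (O1, C2 to C8a in the chroman; C1' to C13' in the side chain); the (S,S)-configured BOXAX ligand is assumed to favour the alkene face that leads to the natural C2 configuration, and its (R,R)-antipode would be used if the sense turned out opposite.

**Route**

Step 1
Reactants: 1 4-methoxy-2-methylphenol
Product: 2 2-bromo-4-methoxy-6-methylphenol
Conditions: NBS (1.0 equiv), CH2Cl2, 0 °C
Reagents that add atoms: N-bromosuccinimide O=C1CCC(=O)N1Br
Why: Electrophilic aromatic bromination: the free hydroxyl is the strongest activating group and C6 is its only free ortho/para position (C2 and C4 are substituted), so one equivalent of N-bromosuccinimide should brominate there.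

Step 2
Reactants: 2 2-bromo-4-methoxy-6-methylphenol; 3 4-bromo-2-methylbut-1-ene
Product: 5 4-methoxy-2-methyl-6-(3-methylbut-3-en-1-yl)phenol, via (3-methylbut-3-en-1-yl)zinc bromide 4 (not isolated)
Conditions: 3 (2.2 equiv), Zn, LiCl, THF, 40 °C; then 2, Pd(OAc)2 (2 mol %), SPhos (4 mol %), THF, rt
Reagents that add atoms: none
Why: Negishi coupling: zinc inserts into the primary bromide 3 to give 4, and palladium with the bulky biarylphosphine SPhos should couple this primary alkylzinc halide with the aryl bromide faster than the free phenol protonates it (the excess of 4 covers any loss), the 1,1-disubstituted alkene staying untouched.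

Step 3
Reactants: 5 4-methoxy-2-methyl-6-(3-methylbut-3-en-1-yl)phenol; 6 but-3-en-2-one (methyl vinyl ketone)
Product: 7 (3E)-5-[(2S)-6-methoxy-2,8-dimethylchroman-2-yl]pent-3-en-2-one
Conditions: Pd(OCOCF3)2 (10 mol %), (S,S)-Bn-BOXAX (40 mol %), p-benzoquinone (4 equiv), 6 (5 equiv), CH2Cl2, rt
Reagents that add atoms: none
Why: Enantioselective domino Wacker–Heck reaction: the chiral bis(oxazoline)–palladium complex controls the alkene face in the 6-exo-trig oxypalladation that closes the dihydropyran ring and sets C2, the resulting alkylpalladium (no beta-hydrogen, quaternary neighbour) inserts 6, and beta-hydride elimination releases the E-enone while benzoquinone reoxidises zerovalent palladium to divalent palladium.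

Step 4
Reactants: 7 (3E)-5-[(2S)-6-methoxy-2,8-dimethylchroman-2-yl]pent-3-en-2-one
Product: 8 (2R,3E)-5-[(2S)-6-methoxy-2,8-dimethylchroman-2-yl]pent-3-en-2-ol
Conditions: (S)-2-methyl-CBS-oxazaborolidine (20 mol %), catecholborane (1.8 equiv), toluene, −78 °C; aqueous work-up
Reagents that add atoms: none
Why: Corey–Bakshi–Shibata reduction: the oxazaborolidine–borane complex binds the ketone with the alkenyl group as the large substituent and delivers hydride to one carbonyl face in a 1,2-sense, which by the established model for the (S)-catalyst should give the 2R carbinol (the later C4'–O centre).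

Step 5
Reactants: 8 (2R,3E)-5-[(2S)-6-methoxy-2,8-dimethylchroman-2-yl]pent-3-en-2-ol
Product: 9 (2R)-5-[(2R)-6-methoxy-2,8-dimethylchroman-2-yl]pentan-2-ol
Conditions: H2 (1 atm), 5% Pt/C, EtOAc, rt
Reagents that add atoms: none
Why: Heterogeneous catalytic hydrogenation of the disubstituted alkene; platinum on carbon in a neutral solvent should keep allylic C–O hydrogenolysis low, and no stereocentre is formed or changed (the C2 descriptor switches from S to R only because the side chain loses priority on saturation).

Step 6
Reactants: 9 (2R)-5-[(2R)-6-methoxy-2,8-dimethylchroman-2-yl]pentan-2-ol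
Product: 10 (2R)-5-[(2R)-6-methoxy-2,8-dimethylchroman-2-yl]pentan-2-yl 4-methylbenzenesulfonate
Conditions: TsCl (1.5 equiv), pyridine, DMAP (cat.), CH2Cl2, 0 °C to rt
Reagents that add atoms: 4-methylbenzenesulfonyl chloride Cc1ccc(cc1)S(Cl)(=O)=O
Why: O-Sulfonylation of the secondary alcohol (nucleophilic catalysis by DMAP); the C–O bond is not broken, so C4' keeps its R configuration.

Step 7
Reactants: 11 (6R)-8-bromo-2,6-dimethyloct-2-ene ((R)-citronellyl bromide)
Product: 13 (4R)-4,8-dimethylnon-7-en-1-ol, via [(3R)-3,7-dimethyloct-6-en-1-yl]magnesium bromide 12 (not isolated)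
Conditions: Mg, THF, reflux; then paraformaldehyde, 0 °C to rt; 1 M HCl
Reagents that add atoms: paraformaldehyde (as formaldehyde) C=O
Why: Grignard formation followed by 1,2-addition to formaldehyde (one-carbon homologation; the new CH2OH carbon becomes C5'); the stereocentre is neither at nor next to the metal-bearing carbon and is not affected.

Step 8
Reactants: 13 (4R)-4,8-dimethylnon-7-en-1-ol
Product: 14 (4R)-4,8-dimethylnonan-1-ol
Conditions: H2 (1 atm), 10% Pd/C, EtOAc, rt
Reagents that add atoms: none
Why: Heterogeneous catalytic hydrogenation of the trisubstituted alkene, which creates no stereocentre (C8 carries two methyl groups) and leaves C4 untouched.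

Step 9
Reactants: 14 (4R)-4,8-dimethylnonan-1-ol
Product: 15 (4R)-1-bromo-4,8-dimethylnonane
Conditions: CBr4, PPh3, CH2Cl2, 0 °C
Reagents that add atoms: tetrabromomethane BrC(Br)(Br)Br
Why: Appel reaction: the primary alcohol is activated as an alkoxyphosphonium ion and displaced by bromide in an SN2 step far from the stereocentre.

Step 10
Reactants: 10 (2R)-5-[(2R)-6-methoxy-2,8-dimethylchroman-2-yl]pentan-2-yl 4-methylbenzenesulfonate; 15 (4R)-1-bromo-4,8-dimethylnonane
Product: 17 (2R)-6-methoxy-2,8-dimethyl-2-[(4R,8R)-4,8,12-trimethyltridecyl]chromane, via [(4R)-4,8-dimethylnonyl]magnesium bromide 16 (not isolated)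
Conditions: 15 (2 equiv), Mg, THF, 40 °C; then 10, CuI (10 mol %), TMEDA (20 mol %), LiOMe (1 equiv), THF, 0 °C
Reagents that add atoms: none
Why: Magnesium inserts into 15 to give 16, which transmetalates to an alkylcuprate; this attacks C4' of 10 from the side opposite to the tosylate (oxidative addition at monovalent copper with inversion, then reductive elimination from trivalent copper with retention), so the C4'–C5' bond forms with net inversion and the whole C27 skeleton is complete. The closest known reaction type is the copper-catalysed cross-coupling of unactivated secondary alkyl tosylates with alkyl Grignard reagents (CuI/TMEDA/LiOMe), an SN2-type process. No ring is closed. The one new stereocentre, C4', should become R because the carbinol centre set by the reagent-controlled reduction of step 4 is inverted, while C2 and C8' lie four bonds away and are not touched. The step needs substitution to win over E2 elimination, over single-electron pathways that would scramble C4', and over participation by the ring oxygen: the electrophile is a 1-methylalkyl sulfonate between unbranched CH2 groups (the least hindered secondary type), the nucleophile is a primary alkyl group, the ligated copper catalyst works at 0 °C, and the tert-alkyl aryl ether oxygen is too hindered and too weakly basic to act as a neighbouring group. Apart from the sulfonate only aryl ethers are present, which are inert to the Grignard reagent.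

Step 11
Reactants: 17 (2R)-6-methoxy-2,8-dimethyl-2-[(4R,8R)-4,8,12-trimethyltridecyl]chromane
Product: 18 (2R)-2,8-dimethyl-2-[(4R,8R)-4,8,12-trimethyltridecyl]chroman-6-ol (delta-tocopherol)
Conditions: NaSEt (5 equiv), DMF, 130 °C, argon; then 1 M HCl
Reagents that add atoms: none
Why: Nucleophilic demethylation of the aryl methyl ether: the thiolate attacks the methyl carbon in an SN2 step, whereas the tert-alkyl aryl ether of the dihydropyran ring cannot react this way, and no stereocentre is involved.

**Compound list**
1 | 4-methoxy-2-methylphenol | Cc1cc(OC)ccc1O | starting material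
2 | 2-bromo-4-methoxy-6-methylphenol | Cc1cc(OC)cc(Br)c1O | intermediate
3 | 4-bromo-2-methylbut-1-ene | C=C(C)CCBr | starting material
4 | (3-methylbut-3-en-1-yl)zinc bromide | C=C(C)CC[Zn]Br | intermediate
5 | 4-methoxy-2-methyl-6-(3-methylbut-3-en-1-yl)phenol | Cc1cc(OC)cc(CCC(C)=C)c1O | intermediate
6 | but-3-en-2-one (methyl vinyl ketone) | C=CC(C)=O | starting material
7 | (3E)-5-[(2S)-6-methoxy-2,8-dimethylchroman-2-yl]pent-3-en-2-one | Cc1cc(OC)cc2c1O[C@](C)(C/C=C/C(C)=O)CC2 | intermediate
8 | (2R,3E)-5-[(2S)-6-methoxy-2,8-dimethylchroman-2-yl]pent-3-en-2-ol | Cc1cc(OC)cc2c1O[C@](C)(C/C=C/[C@@H](C)O)CC2 | intermediate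
9 | (2R)-5-[(2R)-6-methoxy-2,8-dimethylchroman-2-yl]pentan-2-ol | Cc1cc(OC)cc2c1O[C@](C)(CCC[C@@H](C)O)CC2 | intermediate
10 | (2R)-5-[(2R)-6-methoxy-2,8-dimethylchroman-2-yl]pentan-2-yl 4-methylbenzenesulfonate | Cc1cc(OC)cc2c1O[C@](C)(CCC[C@@H](C)OS(=O)(=O)c3ccc(C)cc3)CC2 | intermediate
11 | (6R)-8-bromo-2,6-dimethyloct-2-ene ((R)-citronellyl bromide) | BrCC[C@H](C)CCC=C(C)C | starting material
12 | [(3R)-3,7-dimethyloct-6-en-1-yl]magnesium bromide | Br[Mg]CC[C@H](C)CCC=C(C)C | intermediate
13 | (4R)-4,8-dimethylnon-7-en-1-ol | OCCC[C@H](C)CCC=C(C)C | intermediate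
14 | (4R)-4,8-dimethylnonan-1-ol | OCCC[C@H](C)CCCC(C)C | intermediate
15 | (4R)-1-bromo-4,8-dimethylnonane | BrCCC[C@H](C)CCCC(C)C | intermediate
16 | [(4R)-4,8-dimethylnonyl]magnesium bromide | Br[Mg]CCC[C@H](C)CCCC(C)C | intermediate
17 | (2R)-6-methoxy-2,8-dimethyl-2-[(4R,8R)-4,8,12-trimethyltridecyl]chromane (delta-tocopherol methyl ether) | Cc1cc(OC)cc2c1O[C@](C)(CCC[C@H](C)CCC[C@H](C)CCCC(C)C)CC2 | intermediate
18 | (2R)-2,8-dimethyl-2-[(4R,8R)-4,8,12-trimethyltridecyl]chroman-6-ol (delta-tocopherol) | Cc1cc(O)cc2c1O[C@](C)(CCC[C@H](C)CCC[C@H](C)CCCC(C)C)CC2 | target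

**Step count and risks**

Total step count: 11. Longest linear sequence: 8 steps (steps 1 to 6, 10 and 11).

Steps most likely to fail:

1. Step 10 (key coupling). E2 elimination of the secondary tosylate by the basic organometallic may outrun substitution, and a competing single-electron pathway at copper would erode the inversion at C4'. The fallback replaces the organocopper coupling by alkylation of a sulfone-stabilised carbanion; it sets out from 9 and 15 and comes back at 17. Alcohol 9 would be converted with Tf2O and 2,6-lutidine (CH2Cl2, −78 °C) into (2R)-5-[(2R)-6-methoxy-2,8-dimethylchroman-2-yl]pentan-2-yl trifluoromethanesulfonate F1. Bromide 15 would be converted with PhSO2Na (DMF, 60 °C) into {[(4R)-4,8-dimethylnonyl]sulfonyl}benzene F2. The lithio derivative of F2 (n-BuLi, THF, −78 °C) should displace the triflate of F1 with inversion at C4' and give (2R)-2-[(4S,8R)-5-(benzenesulfonyl)-4,8,12-trimethyltridecyl]-6-methoxy-2,8-dimethylchromane F3 as both C5' epimers. Reductive desulfonylation (6% Na(Hg), Na2HPO4, MeOH) would then return 17.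

2. Step 2 (Negishi coupling on the unprotected bromophenol). Protonation of the alkylzinc reagent by the phenol and slow oxidative addition into the electron-rich aryl bromide may stall the coupling. The fallback builds the side chain from an aldehyde instead of a cross-coupling; it sets out from 1 and comes back at 5, bypassing steps 1 and 2. ortho-Formylation of 1 (MgCl2, Et3N, paraformaldehyde, MeCN, reflux) would give 2-hydroxy-5-methoxy-3-methylbenzaldehyde F4. Claisen–Schmidt condensation with acetone (aqueous NaOH) would give (3E)-4-(2-hydroxy-5-methoxy-3-methylphenyl)but-3-en-2-one F5. Hydrogenation (H2, Pd/C, EtOAc) would give 4-(2-hydroxy-5-methoxy-3-methylphenyl)butan-2-one F6, and Wittig methylenation (Ph3PCH3Br, KOtBu in excess, THF) would deliver 5.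

3. Step 4 (reagent-controlled reduction). Hydride delivery may not discriminate the two carbonyl faces well enough for an alkenyl methyl ketone, or conjugate reduction may compete. The fallback sets C4' by enzymatic resolution with stereoconvergent recycling instead of asymmetric reduction; it sets out from 7 and comes back at 9. Hydrogenation of 7 (H2, Pd/C, EtOAc) would give 5-[(2R)-6-methoxy-2,8-dimethylchroman-2-yl]pentan-2-one F7, and NaBH4 (MeOH) would give (2RS)-5-[(2R)-6-methoxy-2,8-dimethylchroman-2-yl]pentan-2-ol F8 as both C4' epimers. Candida antarctica lipase B with vinyl acetate should acylate the 4'R epimer to (2R)-5-[(2R)-6-methoxy-2,8-dimethylchroman-2-yl]pentan-2-yl acetate F9, following the usual preference of this lipase for R-configured methyl carbinols. The recovered 4'S alcohol would be converted into the same acetate F9 by Mitsunobu inversion (AcOH, PPh3, DIAD), and methanolysis of F9 (K2CO3, MeOH) would return 9.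

Further compounds
F1 | step 10 | (2R)-5-[(2R)-6-methoxy-2,8-dimethylchroman-2-yl]pentan-2-yl trifluoromethanesulfonate | Cc1cc(OC)cc2c1O[C@](C)(CCC[C@@H](C)OS(=O)(=O)C(F)(F)F)CC2
F2 | step 10 | {[(4R)-4,8-dimethylnonyl]sulfonyl}benzene | O=S(=O)(CCC[C@H](C)CCCC(C)C)c1ccccc1
F3 | step 10 | (2R)-2-[(4S,8R)-5-(benzenesulfonyl)-4,8,12-trimethyltridecyl]-6-methoxy-2,8-dimethylchromane (both C5' epimers) | Cc1cc(OC)cc2c1O[C@](C)(CCC[C@H](C)C(CC[C@H](C)CCCC(C)C)S(=O)(=O)c3ccccc3)CC2
F4 | step 2 | 2-hydroxy-5-methoxy-3-methylbenzaldehyde | Cc1cc(OC)cc(C=O)c1O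
F5 | step 2 | (3E)-4-(2-hydroxy-5-methoxy-3-methylphenyl)but-3-en-2-one | CC(=O)/C=C/c1cc(OC)cc(C)c1O
F6 | step 2 | 4-(2-hydroxy-5-methoxy-3-methylphenyl)butan-2-one | CC(=O)CCc1cc(OC)cc(C)c1O
F7 | step 4 | 5-[(2R)-6-methoxy-2,8-dimethylchroman-2-yl]pentan-2-one | Cc1cc(OC)cc2c1O[C@](C)(CCCC(C)=O)CC2
F8 | step 4 | (2RS)-5-[(2R)-6-methoxy-2,8-dimethylchroman-2-yl]pentan-2-ol (both C4' epimers) | Cc1cc(OC)cc2c1O[C@](C)(CCCC(C)O)CC2
F9 | step 4 | (2R)-5-[(2R)-6-methoxy-2,8-dimethylchroman-2-yl]pentan-2-yl acetate | Cc1cc(OC)cc2c1O[C@](C)(CCC[C@@H](C)OC(C)=O)CC2
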